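**Strategy.** Everything rests on cutting ring C, the trioxygenated benzene, at C2–C3 and C4–C5 (C1 aryloxy carbon, C2 central C–OH, C3 outer C–OH, C5 chain carbon). Ring C atoms C5, C6, C1 and C2 then equal C6, C5, C4 and C3 of a 6-alkyl-4-aryloxy-3-methoxy-2-pyrone, and C3 plus C4 come from ketene diethyl acetal. In one operation, cycloaddition, carbon dioxide extrusion and ethanol loss build ring C with its three oxygens distinguished as ethyl, methyl and aryl ethers. The pyrone is made from triacetic acid lactone by side-chain benzylation, C3 methoxylation through a diazo compound and tosylate-for-aryloxide exchange at C4; BBr3 finally frees all four phenols.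

Key step: step 9

Remark: every isolated compound is achiral; bridged lactone 15 forms as a racemate and loses both stereocentres in the same flask. 4-(Benzyloxy)benzaldehyde replaces the free hydroxy aldehyde so that the olefination needs no extra base and the benzyl group falls in the hydrogenation. The C3 oxygen is introduced already methylated, so no free 3,4-dihydroxypyrone has to be handled or differentiated.

**Step 1**
Reactants: 1 3-methoxybenzyl bromide
Product: 2 (3-methoxybenzyl)triphenylphosphonium bromide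
Conditions: PPh3, PhMe, reflux
Reagents that add atoms: triphenylphosphine, c1ccc(cc1)P(c1ccccc1)c1ccccc1
Why: SN2 quaternisation of triphenylphosphine by a benzylic bromide (phosphonium salt formation) is fast, and the salt should precipitate from toluene.

**Step 2**
Reactants: 2 (3-methoxybenzyl)triphenylphosphonium bromide; 3 4-(benzyloxy)benzaldehyde
Product: 5 1-(benzyloxy)-4-[(E/Z)-2-(3-methoxyphenyl)ethenyl]benzene, via benzylidene phosphorane 4 (not isolated)
Conditions: KOtBu, THF, 0 °C → rt
Reagents that add atoms: none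
Why: Wittig olefination of a non-enolisable aryl aldehyde by a semi-stabilised benzylic ylide is reliable, and the alkene geometry is irrelevant because the double bond is saturated in the next step.

**Step 3**
Reactants: 5 1-(benzyloxy)-4-[(E/Z)-2-(3-methoxyphenyl)ethenyl]benzene
Product: 6 4-[2-(3-methoxyphenyl)ethyl]phenol
Conditions: H2 (1 atm), 10% Pd/C, EtOAc/EtOH, rt
Reagents that add atoms: none
Why: Heterogeneous catalytic hydrogenation should saturate the stilbene and hydrogenolyse the benzyl ether in one flask, while the aryl methyl ether is inert.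

**Step 4**
Reactants: 7 4-hydroxy-6-methyl-2H-pyran-2-one (triacetic acid lactone); 1 3-methoxybenzyl bromide
Product: 9 4-hydroxy-6-[2-(3-methoxyphenyl)ethyl]-2H-pyran-2-one, via lactone dianion dilithium salt 8 (not isolated)
Conditions: LDA (2.3 equiv), THF/DMPU, −78 °C; then 1, −78 → 0 °C; aq. HCl
Reagents that add atoms: none
Why: Dianion alkylation of a vinylogous β-keto lactone (as for acetoacetate dianions) should occur at the last-formed, most basic methyl carbanion and not at O4 or C3.

**Step 5**
Reactants: 9 4-hydroxy-6-[2-(3-methoxyphenyl)ethyl]-2H-pyran-2-one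
Product: 10 3-diazo-6-[2-(3-methoxyphenyl)ethyl]-2H-pyran-2,4(3H)-dione
Conditions: p-ABSA, Et3N, MeCN, 0 °C → rt
Reagents that add atoms: 4-acetamidobenzenesulfonyl azide (p-ABSA), CC(=O)Nc1ccc(cc1)S(=O)(=O)N=[N+]=[N-]
Why: Regitz diazo transfer to the acidic C3 position of the pyran-2,4-dione tautomer is established for 4-hydroxy-2-pyrones and 4-hydroxycoumarins.

**Step 6**
Reactants: 10 3-diazo-6-[2-(3-methoxyphenyl)ethyl]-2H-pyran-2,4(3H)-dione
Product: 11 4-hydroxy-3-methoxy-6-[2-(3-methoxyphenyl)ethyl]-2H-pyran-2-one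
Conditions: Rh2(OAc)4 (1 mol%), MeOH, 50 °C
Reagents that add atoms: methanol, CO
Why: Rhodium-carbenoid O–H insertion of a cyclic α-diazo-β-dicarbonyl compound into the solvent alcohol should place the methyl ether on C3, and the product rests as the 4-hydroxy-2-pyrone tautomer.

**Step 7**
Reactants: 11 4-hydroxy-3-methoxy-6-[2-(3-methoxyphenyl)ethyl]-2H-pyran-2-one
Product: 12 3-methoxy-6-[2-(3-methoxyphenyl)ethyl]-2-oxo-2H-pyran-4-yl 4-methylbenzenesulfonate
Conditions: TsCl, Et3N, CH2Cl2, 0 °C → rt
Reagents that add atoms: 4-methylbenzenesulfonyl chloride, Cc1ccc(cc1)S(Cl)(=O)=O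
Why: O-sulfonylation of the only hydroxyl, an acidic vinylogous acid, is standard for 4-hydroxy-2-pyrones and gives a stable enol tosylate.

**Step 8**
Reactants: 12 3-methoxy-6-[2-(3-methoxyphenyl)ethyl]-2-oxo-2H-pyran-4-yl 4-methylbenzenesulfonate; 6 4-[2-(3-methoxyphenyl)ethyl]phenol
Product: 13 3-methoxy-4-{4-[2-(3-methoxyphenyl)ethyl]phenoxy}-6-[2-(3-methoxyphenyl)ethyl]-2H-pyran-2-one
Conditions: Cs2CO3, MeCN, rt → 50 °C
Reagents that add atoms: none
Why: Addition–elimination (vinylic substitution) of the phenoxide at C4, the β-carbon of the unsaturated lactone, should expel tosylate, as known for 4-sulfonyloxy- and 4-halo-2-pyrones and coumarins with O-, N- and S-nucleophiles.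

**Step 9**
Reactants: 13 3-methoxy-4-{4-[2-(3-methoxyphenyl)ethyl]phenoxy}-6-[2-(3-methoxyphenyl)ethyl]-2H-pyran-2-one; 14 ketene diethyl acetal (1,1-diethoxyethene)
Product: 17 1-ethoxy-2-methoxy-3-{4-[2-(3-methoxyphenyl)ethyl]phenoxy}-5-[2-(3-methoxyphenyl)ethyl]benzene, via bridged lactone cycloadduct 15 (not isolated), via diethoxy cyclohexadiene 16 (not isolated)
Conditions: 14 (10 equiv), iPr2NEt (0.2 equiv), mesitylene, sealed tube, 160 °C
Reagents that add atoms: none
Why: Proposed new method: the nucleophilic CH2 of the ketene acetal should attack pyrone C6, the electrophilic far end of the dienyl lactone, and the acetal carbon should then bond to C3 in a strongly asynchronous [4+2] addition to give bridged lactone 15, which loses CO2 by retro-[4+2] to diene 16 and then ethanol to become aromatic. The closest known reaction type is the inverse-electron-demand Diels–Alder reaction of 2-pyrones bearing an ester or halogen acceptor with ketene acetals or enol ethers, which likewise ends in decarboxylation and alcohol loss to give alkoxyarenes; a pyrone carrying only the C3 methoxy and C4 aryloxy donors has not been shown to react this way, hence the excess dienophile and the high temperature. Ring C is closed by an intermolecular [4+2] annulation that forms C6–CH2 and C3–C(OEt)2, six-membered closure at C3 being preferred over four-membered closure at C5. No stereocentre survives, because the two bridgehead centres of racemic 15 are erased on aromatisation. The step needs regioselectivity, which the matched polarity of C6 (acceptor) and the acetal CH2 (donor) should secure, and chemoselectivity against attack at C4 with loss of aryloxide, which the aprotic, amine-buffered medium and the donor character of the C4 oxygen should disfavour.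

**Step 10**
Reactants: 17 1-ethoxy-2-methoxy-3-{4-[2-(3-methoxyphenyl)ethyl]phenoxy}-5-[2-(3-methoxyphenyl)ethyl]benzene
Product: 18 perrottetin F
Conditions: BBr3 (8 equiv), CH2Cl2, −78 °C → rt; then H2O
Reagents that add atoms: none
Why: Lewis-acid ether cleavage by BBr3 (bromide attack at the alkyl carbon of each borane-complexed aryl alkyl ether) should remove the three methyl groups and the ethyl group, while the diaryl ether has no sp3 carbon on oxygen and stays intact.

**Compound list**

1 | 3-methoxybenzyl bromide | COc1cccc(CBr)c1 | starting material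
2 | (3-methoxybenzyl)triphenylphosphonium bromide | COc1cccc(C[P+](c2ccccc2)(c2ccccc2)c2ccccc2)c1.[Br-] | intermediate
3 | 4-(benzyloxy)benzaldehyde | O=Cc1ccc(OCc2ccccc2)cc1 | starting material
4 | (3-methoxybenzylidene)triphenylphosphorane | COc1cccc(C=P(c2ccccc2)(c2ccccc2)c2ccccc2)c1 | intermediate (not isolated)
5 | 1-(benzyloxy)-4-[(E/Z)-2-(3-methoxyphenyl)ethenyl]benzene, mixture of alkene isomers | COc1cccc(C=Cc2ccc(OCc3ccccc3)cc2)c1 | intermediate
6 | 4-[2-(3-methoxyphenyl)ethyl]phenol | COc1cccc(CCc2ccc(O)cc2)c1 | intermediate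
7 | 4-hydroxy-6-methyl-2H-pyran-2-one (triacetic acid lactone) | CC1=CC(O)=CC(=O)O1 | starting material
8 | dilithium salt of the O4,C7-dianion of triacetic acid lactone | [Li+].[Li+].[CH2-]C1=CC([O-])=CC(=O)O1 | intermediate (not isolated)
9 | 4-hydroxy-6-[2-(3-methoxyphenyl)ethyl]-2H-pyran-2-one | COc1cccc(CCC2=CC(O)=CC(=O)O2)c1 | intermediate
10 | 3-diazo-6-[2-(3-methoxyphenyl)ethyl]-2H-pyran-2,4(3H)-dione | COc1cccc(CCC2=CC(=O)C(=[N+]=[N-])C(=O)O2)c1 | intermediate
11 | 4-hydroxy-3-methoxy-6-[2-(3-methoxyphenyl)ethyl]-2H-pyran-2-one | COc1cccc(CCC2=CC(O)=C(OC)C(=O)O2)c1 | intermediate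
12 | 3-methoxy-6-[2-(3-methoxyphenyl)ethyl]-2-oxo-2H-pyran-4-yl 4-methylbenzenesulfonate | COc1cccc(CCC2=CC(OS(=O)(=O)c3ccc(C)cc3)=C(OC)C(=O)O2)c1 | intermediate
13 | 3-methoxy-4-{4-[2-(3-methoxyphenyl)ethyl]phenoxy}-6-[2-(3-methoxyphenyl)ethyl]-2H-pyran-2-one | COc1cccc(CCC2=CC(Oc3ccc(CCc4cccc(OC)c4)cc3)=C(OC)C(=O)O2)c1 | intermediate
14 | ketene diethyl acetal (1,1-diethoxyethene) | C=C(OCC)OCC | starting material
15 | 8,8-diethoxy-4-methoxy-5-{4-[2-(3-methoxyphenyl)ethyl]phenoxy}-1-[2-(3-methoxyphenyl)ethyl]-2-oxabicyclo[2.2.2]oct-5-en-3-one, racemic, bridgehead configurations tied to each other by the bicycle | COc1cccc(CCC23CC(OCC)(OCC)C(OC)(C(=O)O2)C(Oc2ccc(CCc4cccc(OC)c4)cc2)=C3)c1 | intermediate (not isolated)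
16 | 6,6-diethoxy-1-methoxy-2-{4-[2-(3-methoxyphenyl)ethyl]phenoxy}-4-[2-(3-methoxyphenyl)ethyl]cyclohexa-1,3-diene | CCOC1(OCC)CC(CCc2cccc(OC)c2)=CC(Oc2ccc(CCc3cccc(OC)c3)cc2)=C1OC | intermediate (not isolated)
17 | 1-ethoxy-2-methoxy-3-{4-[2-(3-methoxyphenyl)ethyl]phenoxy}-5-[2-(3-methoxyphenyl)ethyl]benzene | CCOc1cc(CCc2cccc(OC)c2)cc(Oc2ccc(CCc3cccc(OC)c3)cc2)c1OC | intermediate
18 | perrottetin F, 3-{4-[2-(3-hydroxyphenyl)ethyl]phenoxy}-5-[2-(3-hydroxyphenyl)ethyl]benzene-1,2-diol | Oc1cccc(CCc2ccc(Oc3cc(CCc4cccc(O)c4)cc(O)c3O)cc2)c1 | target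

**Step count and risk**

Total steps: 10. Longest linear sequence: 7 steps (steps 4 to 10, from triacetic acid lactone 7); the bibenzyl phenol arm (steps 1 to 3) joins at step 8.

Steps most likely to fail:

1. Step 9 (proposed new method). The cycloaddition may not start because the diene carries two donors and no acceptor, so that thermal oligomerisation of the ketene acetal outruns addition; alternatively the acetal may add at C4 and expel the aryloxide. The fallback uses known chemistry, sets out from phenol 6 and salt 2 and returns at 17. Phenol 6 is joined to 3-bromo-5-ethoxy-4-methoxybenzaldehyde F1 (purchased, or made by O-methylation of 5-bromo-ethylvanillin) in an Ullmann diaryl ether coupling (CuI, N,N-dimethylglycine, Cs2CO3, dioxane, 100 °C). This should give 3-ethoxy-4-methoxy-5-{4-[2-(3-methoxyphenyl)ethyl]phenoxy}benzaldehyde F2. Wittig olefination of F2 with phosphorane 4, generated from 2 with KOtBu in THF, should give 1-ethoxy-2-methoxy-5-[(E/Z)-2-(3-methoxyphenyl)ethenyl]-3-{4-[2-(3-methoxyphenyl)ethyl]phenoxy}benzene F3. Hydrogenation of F3 (H2, Pd/C, EtOAc) should deliver 17, which continues into step 10.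

2. Step 8. The phenoxide may attack sulfur and not C4 (sulfonyl transfer that returns 11 and consumes 6), or addition at the donor-flanked C4 may be too slow. The fallback sets out from 11 and returns at 13. Deoxybromination of 11 (Bu4NBr, P2O5, PhMe, 100 °C) should give 4-bromo-3-methoxy-6-[2-(3-methoxyphenyl)ethyl]-2H-pyran-2-one F4, which has no sulfonyl group to be attacked. Copper-catalysed C–O coupling of F4 with 6 (CuI, N,N-dimethylglycine, Cs2CO3, dioxane, 90 °C) should then give 13.

3. Step 6. The carbenoid may be diverted into ring contraction by Wolff-type rearrangement, into insertion into the hydroxyl of product already formed, or the lactone may be opened by methanol. The fallback sets out from 9 and returns at 12. Electrophilic C3 hydroxylation of 9 with dimethyldioxirane (acetone, 0 °C) should give 3,4-dihydroxy-6-[2-(3-methoxyphenyl)ethyl]-2H-pyran-2-one F5. Selective sulfonylation of its more acidic C4 hydroxyl (TsCl, 1.0 equiv, Et3N, CH2Cl2, −20 °C) should give 3-hydroxy-6-[2-(3-methoxyphenyl)ethyl]-2-oxo-2H-pyran-4-yl 4-methylbenzenesulfonate F6. O-Methylation of the remaining C3 hydroxyl of F6 (MeI, K2CO3, acetone, rt) should give 12.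

**Further compounds**

F1 | step 9 | 3-bromo-5-ethoxy-4-methoxybenzaldehyde | CCOc1cc(C=O)cc(Br)c1OC
F2 | step 9 | 3-ethoxy-4-methoxy-5-{4-[2-(3-methoxyphenyl)ethyl]phenoxy}benzaldehyde | CCOc1cc(C=O)cc(Oc2ccc(CCc3cccc(OC)c3)cc2)c1OC
F3 | step 9 | 1-ethoxy-2-methoxy-5-[(E/Z)-2-(3-methoxyphenyl)ethenyl]-3-{4-[2-(3-methoxyphenyl)ethyl]phenoxy}benzene | CCOc1cc(C=Cc2cccc(OC)c2)cc(Oc2ccc(CCc3cccc(OC)c3)cc2)c1OC
F4 | step 8 | 4-bromo-3-methoxy-6-[2-(3-methoxyphenyl)ethyl]-2H-pyran-2-one | COc1cccc(CCC2=CC(Br)=C(OC)C(=O)O2)c1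
F5 | step 6 | 3,4-dihydroxy-6-[2-(3-methoxyphenyl)ethyl]-2H-pyran-2-one | COc1cccc(CCC2=CC(O)=C(O)C(=O)O2)c1
F6 | step 6 | 3-hydroxy-6-[2-(3-methoxyphenyl)ethyl]-2-oxo-2H-pyran-4-yl 4-methylbenzenesulfonate | COc1cccc(CCC2=CC(OS(=O)(=O)c3ccc(C)cc3)=C(O)C(=O)O2)c1
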